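The numbers in the tables come from a simulation for substances that don't exist; noise was put on by code.

How much complex with two exchanged stands at the end of midnight? Answer it by counting turnovers, then bracket the count.

| setting | elm | alder | autumn | midnight | dusk |
|---|---|---|---|---|---|
| starting complex | 0.20 M | 0.20 M | 0.20 M | 0.20 M | 0.20 M |
| incoming ligand | 0.74 equiv | 2.2 equiv | 1.00 equiv | 2.50 equiv | 1.20 equiv |
| remark | run made earlier | run made earlier |  |  |  |
| time |  |  | 4.0 min | 4.0 min | 4.0 min |

| run | time / min | complex with two exchanged / % | complex with one exchanged / % |
|---|---|---|---|
| elm | 0.500 | 0 | 5.5 |
| elm | 1.00 | 0 | 8.5 |
| elm | 1.50 | 0.5 | 11.0 |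
| elm | 2.50 | 0.5 | 12.7 |
| elm | 3.00 | 0.1 | 12.5 |
| elm | 4.00 | 0.1 | 12.8 |
| alder | 0.200 | 0 | 7.9 |
| alder | 0.667 | 0 | 18.8 |
| alder | 1.00 | 0.4 | 24.3 |
| alder | 1.50 | 1.1 | 28.1 |
| alder | 2.50 | 1.9 | 32.3 |
| alder | 3.00 | 1.7 | 33.1 |
| alder | 4.00 | 3.0 | 33.4 |

(each reading ± 0.3 percentage points)

* which of these holds the largest part of the starting complex at the end of autumn (complex with two exchanged / starting complex / complex with one exchanged)
* which of these holds the largest part of the starting complex at the end of midnight (complex with two exchanged / starting complex / complex with one exchanged)
* which of these holds the largest part of the starting complex at the end of dusk (complex with two exchanged / starting complex / complex with one exchanged)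
* how much complex with two exchanged is there at the end of midnight, in percent of the starting complex charged

- a species is counted by the starting complex in it: one side product counts as two
- amounts and yields of complex with one exchanged count crystals too
- given per volume of solution although it is solid: crystals
- the earlier runs were read with a standard deviation of 0.3 percentage points
- what may be going on: starting complex + incoming ligand -> leaving ligand + complex with one exchanged; complex with one exchanged + incoming ligand -> leaving ligand + complex with two exchanged; starting complex + complex with one exchanged -> side product; crystals <-> complex with one exchanged

Start from alder, whose ligand charge lies nearer midnight's than elm's does. Average its complex with one exchanged over the run by trapezoids: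

mean level = 26.8% of the charge

Divide the final complex with two exchanged by this level:

3.0% / 26.8% = 0.112

Call this the turnover count: the fraction of the standing complex with one exchanged that passes on during the run. Treat the second exchange as pseudo-first-order in complex with one exchanged, and assume the incoming ligand keeps a like share of its charge in both flasks. With the same 0.20 M of starting complex and the same 4.0 min in both flasks, the count then scales with the equivalents, so midnight gets 0.127.

For the lower bound, keep alder's mean level:

3.41%

For the upper bound, raise that level in proportion to the ligand. This is generous, because from elm to alder the final level grew 2.61-fold on 2.97-fold ligand, less than proportionally: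

3.87%

The single alder reading carries a scatter of 0.3 percentage points, which widens the bracket to 3.07% and 4.26%.

The forecast says 3.3%, below the narrow bracket but inside the wide one. It picks starting complex for autumn, starting complex for dusk and complex with one exchanged for midnight, with the words “Starting complex leads in both” for the first two.

Midnight gives 3.93% of complex with two exchanged, above the narrow bracket but inside the wide one, and all three picks hold: 39.3% of starting complex in autumn, 32.5% of starting complex in dusk, and 36.6% of complex with one exchanged in midnight.

    starting complex + incoming ligand → leaving ligand + complex with one exchanged (k = 0.0160 M⁻¹ s⁻¹)
    complex with one exchanged + incoming ligand → leaving ligand + complex with two exchanged (k = 0.00140 M⁻¹ s⁻¹)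
    starting complex + complex with one exchanged → side product (k = 0.0540 M⁻¹ s⁻¹)
    crystals ⇌ complex with one exchanged, rate k4*(cs4 - [complex with one exchanged]) while solid is left; crystals form when [complex with one exchanged] > cs4 (solubility = 0.110 M, k = 0.440 s⁻¹)

Now charge midnight's recipe at 0.080 M, holding the equivalents and the time. The ligand concentration falls with the charge, so this reckoning scales the count down to 0.0509. This neighbour ends with 32.0% of complex with one exchanged, all forms counted. Alder's ratio of mean to final level, 0.802, then gives 1.31% of complex with two exchanged. The neighbour holds 1.23%.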